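## Structural features

The target is an achiral, fully aromatic benzofuran whose benzo ring (ring A) and furan ring (ring B) carry five substituents. These are a 4-hydroxyphenyl group (ring C) on C2, a 2,4-dihydroxybenzoyl group (ring E) on C3, hydroxyls on C4 and C6, and a 2-(4-hydroxyphenyl)prop-2-enoyl group (ring D on the α-carbon of an enone) on C7; only C5 bears hydrogen. There is no stereocentre, so no configuration has to be set; the one sp3 centre that appears in the route is racemic and is erased in the last step. The fragile element is the 1,1-disubstituted enone on C7. Its unsubstituted CH2 terminus is an unhindered Michael acceptor beside the C6 hydroxyl, so base or strong acid can close a chromanone by oxa-Michael addition, halide can add to it, and it can oligomerise. Six free phenols, four of them on the acylated rings A and E, also rule out enolate or Mannich chemistry once they are unmasked. The real difficulties are the crowded C3 ketone, wedged between ring C on C2 and the C4 oxygen, and the order in which the enone and the phenols are released. Ring E is a benzene with the ketone carbon on C1, oxygen on C2 and C4, and hydrogen on C3, C5 and C6. That is the pattern a butadiene oxygenated twice on C1 and once on C3 lays onto the two carbons of an ethynyl ketone, and the key step uses it to grow ring E on a small ynone already seated at C3.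

## Logic of the disconnections

18 from 16 (through 17). The C=CH2 bond is retraced to a C–H and a C–S bond, so the methylene is stored as a CH2–S-aryl group. An exposed enone should not survive the Lewis acid and bromide needed to free six phenols, and any base-mediated release would hand it to the C6 phenoxide. The gain is that the Michael acceptor exists only in the last flask. The demand is an S-oxidation that leaves six phenols alone and a thermal syn-elimination that needs no base.

16 from 15. Six aryl O–CH3 bonds are cut at once. Methyl ethers are the one phenol protection that tolerates every earlier step (Grignard reagents, hot Pd/Ag, Lewis-acid acylation, enolate alkylation). The price is a hard Lewis acid, acceptable because 15 holds no enone and its sulfide should be inert.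

15 from 13 and 14. The Cα–CH2 bond is cut; 14 is a one-carbon electrophile that brings its own leaving group for later. 13 has a single enolisable position, so the alkylation has no regiochemical question, but it must go on carbon and not on oxygen.

13 from 11 and 12. The C7–acyl bond is cut, removing ring D and two carbons. Ring A of 11 has only C5 and C7 open. The forward acylation must choose C7 over C5 and ring A over rings C and E.

11 from 10. One O–CH3 bond on ring E is cut. The step is simple but needed so that the phenol does not consume acylating agent or base later.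

10 from 7 and 8 (through 9). The C1–C2 and C5–C6 bonds of ring E are cut. A whole arene with its two oxygens in place reduces to a three-carbon ynone and a four-carbon diene. The crowded C3 then only has to carry an ethynyl ketone, not accept an ortho-substituted aryl nucleophile. The forward step needs a single orientation of the cycloaddition and clean aromatisation.

7 from 5 and 6. The bond between the carbonyl carbon and the alkyne is cut. Single addition is needed, and the terminal ynone must not be attacked by the amine that is released.

5 from 4. The acyl C–O bond is exchanged for C–N. This makes the single addition above possible at a hindered, electron-rich carbonyl.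

4 from 3. The C3–C3a bond is cut. The precursor is an open aryl enol ether with two equivalent ortho positions, so the forward closure has no regiochemical choice.

3 from 1 and 2. The O1–C2 bond is cut, giving a symmetric phenol and an arylpropiolate. The oxygen must add to the aryl-bearing alkyne carbon, which is the only electrophilic one.

## Other disconnections considered

Alternative 1: The cut is O1–C7a. A β-ketoester with the future ring A on its α-carbon, ethyl 2-(3,5-dimethoxyphenyl)-3-(4-methoxyphenyl)-3-oxopropanoate A1, would be oxidised by FeCl3. The enol oxygen would attack an ortho carbon of the dimethoxyphenyl ring, and rearomatisation would close ring B. The intended product is ethyl 4,6-dimethoxy-2-(4-methoxyphenyl)-1-benzofuran-3-carboxylate A2, which is the same compound as 4.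
- In its favour: a cheap iron salt in place of Pd and Ag, and a precursor reachable in one or two steps. On reagent cost it would be the better plan, and in step count it would equal steps 1 and 2.
- Against: the atom mapping does not hold. The aryl carbon on the α-carbon becomes C3a and the attacked ortho carbon becomes C7a. The methoxy groups of a 3,5-dimethoxyphenyl ring therefore end on C5 and C7, and A1 would give ethyl 5,7-dimethoxy-2-(4-methoxyphenyl)-1-benzofuran-3-carboxylate A3, not A2.
- The 4,6-pattern would need ethyl 2-(2,4-dimethoxyphenyl)-3-(4-methoxyphenyl)-3-oxopropanoate A4. Its only free ortho carbon is meta to both methoxy groups, the one position this oxidative mechanism does not activate.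
- Comparison: the chosen closure forms C3–C3a with the ring oxygen already in place from symmetric phenol 1, so the oxygen pattern on C4, C6 and C7a follows from symmetry. Both are oxidative closures of similar length, but only the chosen one maps onto the target.

Alternative 2: The cut is O1–C2, made by isomerisation. A flavone carrying the future ring A on C3, 7-methoxy-2-(4-methoxyphenyl)-3-(2,4,6-trihydroxyphenyl)-4H-chromen-4-one A5, would under base add an ortho phenoxide to C2. The enolate would then expel the pyranone oxygen as a phenoxide, giving [4,6-dihydroxy-2-(4-methoxyphenyl)-1-benzofuran-3-yl](2-hydroxy-4-methoxyphenyl)methanone A6.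
- In its favour: no metal, nothing lost, and the C3 ketone and ring E arrive together with unambiguous oxygenation. On atom economy and mechanistic simplicity of the key step it is the better plan. It equals the chosen plan in avoiding acylation of C3 by a bulky electrophile.
- Against: the addition is formally 5-endo and reversible, so it depends on the product phenoxide being the more stable. A5 needs a biaryl bond between C3 of a 2-arylflavone and a doubly ortho-oxygenated aryl group, a hindered coupling with three phenols to protect and release.
- A6 also carries its oxygens in three different states. Ring A would need reprotection before C7 acylation, and the two remaining methyl ethers would still need a hard Lewis acid.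
- Comparison: structurally it reaches the same skeleton as 10, but with a protection pattern less suited to the endgame. In step economy it should be longer than the chosen plan.

Alternative 3: The cuts are O1–C2, C3–carbonyl and carbonyl–aryl. 3,5-Dimethoxy-2-[(4-methoxyphenyl)ethynyl]phenol A7, 1-iodo-2,4-dimethoxybenzene A8 and carbon monoxide A10 would combine under zerovalent palladium. Oxidative addition of A8 and insertion of A10 give an aroyl–palladium species, the alkyne is activated for anti attack by the phenol oxygen, and reductive elimination gives (2,4-dimethoxyphenyl)[4,6-dimethoxy-2-(4-methoxyphenyl)-1-benzofuran-3-yl]methanone A9, which is identical with 11.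
- In its favour: three bonds and ring B in one operation from simple partners. A7 should be reachable from 1 by ortho-iodination and alkyne coupling, so A9 is reached in about three operations against six for 11. On step economy this alternative is the better one, and in outcome it is equal, since the endgame from 11 is unchanged.
- Against: three selectivities must be won at once. Carbonyl insertion must beat direct aryl transfer, coupling must beat plain cycloisomerisation of the electron-rich alkynylphenol, and C-acylation must beat aroylation of the free phenol. All this is asked of an electron-rich, ortho-substituted aryl iodide, and a toxic gas has to be handled.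
- Comparison: the chosen plan forms the same bonds in separate, individually controllable steps. It builds ring E from acyclic carbons, which fixes the ortho/para oxygen pattern by orbital control, and it leaves the ring E phenol of 10 free for a different protecting group if wanted. It pays for this with about three more steps.

Key step: step 5

Remark on the chemistry: diene 8 is assumed to be a purchasable reagent; if it is not, one silylation (TMSCl, Et3N) of the corresponding β,β-dimethoxy enone would supply it. Enol ether 3 is carried as an E/Z mixture.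

## Route

Step 1
Reactants: 1 3,5-dimethoxyphenol; 2 ethyl 3-(4-methoxyphenyl)propiolate
Product: 3 ethyl 3-(3,5-dimethoxyphenoxy)-3-(4-methoxyphenyl)prop-2-enoate (E/Z mixture)
Conditions: Cs2CO3 (0.3 equiv), DMF, 80 °C
Reagents that add atoms: none
Why: Base-catalysed oxa-Michael addition of the phenoxide of 1 to the aryl-bearing β-carbon of ynoate 2, the only electrophilic alkyne carbon, forms O1–C2 with ring C already on the future C2. Both alkene isomers are usable because the push-pull double bond should isomerise under the conditions of step 2.

Step 2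
Reactants: 3 ethyl 3-(3,5-dimethoxyphenoxy)-3-(4-methoxyphenyl)prop-2-enoate
Product: 4 ethyl 4,6-dimethoxy-2-(4-methoxyphenyl)-1-benzofuran-3-carboxylate
Conditions: Pd(OAc)2 (10 mol %), PPh3 (10 mol %), CF3CO2Ag (2 equiv), PhCl, 110 °C, air
Reagents that add atoms: none
Why: Dehydrogenative cyclisation of a 3-aryloxyacrylate by divalent palladium: palladation of the nucleophilic α-carbon, carboxylate-assisted C–H activation at the ortho carbon of the electron-rich ring and reductive elimination form C3–C3a, and CF3CO2Ag returns zerovalent palladium to the divalent state. The two ortho positions are equivalent, so only the 4,6-dimethoxy isomer can arise.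

Step 3
Reactants: 4 ethyl 4,6-dimethoxy-2-(4-methoxyphenyl)-1-benzofuran-3-carboxylate
Product: 5 N,4,6-trimethoxy-2-(4-methoxyphenyl)-N-methyl-1-benzofuran-3-carboxamide
Conditions: MeNH(OMe)·HCl (3 equiv), iPrMgCl (6 equiv), THF, −20 °C → rt
Reagents that add atoms: N,O-dimethylhydroxylamine hydrochloride, CNOC.Cl
Why: Direct aminolysis of the ester by the chloromagnesium amide gives the Weinreb amide; the small, strongly nucleophilic magnesium amide is suited to the hindered, vinylogous-carbonate-type ester.

Step 4
Reactants: 5 N,4,6-trimethoxy-2-(4-methoxyphenyl)-N-methyl-1-benzofuran-3-carboxamide; 6 ethynylmagnesium bromide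
Product: 7 1-[4,6-dimethoxy-2-(4-methoxyphenyl)-1-benzofuran-3-yl]prop-2-yn-1-one
Conditions: 6 (3 equiv), THF, 0 °C → rt; inverse quench into cold 1 M NaHSO4
Reagents that add atoms: none
Why: Weinreb ketone synthesis: the acetylide adds once and the magnesium chelate of the tetrahedral adduct holds until the quench. Pouring into cold acid protonates the released methoxy(methyl)amine before it can add to the terminal ynone.

Step 5
Reactants: 7 1-[4,6-dimethoxy-2-(4-methoxyphenyl)-1-benzofuran-3-yl]prop-2-yn-1-one; 8 1,1-dimethoxy-3-(trimethylsilyloxy)buta-1,3-diene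
Product: 10 [4,6-dimethoxy-2-(4-methoxyphenyl)-1-benzofuran-3-yl](4-hydroxy-2-methoxyphenyl)methanone, via cyclohexadiene cycloadduct 9 (not isolated)
Conditions: 8 (2.5 equiv), toluene, 80 °C, sealed tube; then 1 M HCl, THF, rt
Reagents that add atoms: none
Why: The HOMO of 8 is largest on the CH2 terminus (pushed by the silyloxy group and, through the diene, by the ketene acetal) and the LUMO of 7 on the terminal alkyne carbon, so a concerted but asynchronous Diels–Alder [4+2] cycloaddition joins the CH2 terminus to the β-carbon and the acetal carbon to the α-carbon, giving cyclohexa-1,4-diene 9. In 9 a methoxy group on the ketal carbon and a hydrogen of the ring CH2 stand 1,4 to each other; acid-promoted loss of methanol aromatises the ring and hydrolysis of the aryl silyl ether frees the phenol, so methoxy ends ortho and hydroxyl para to the ketone. The closest known reaction type is the cycloaddition of 1,1-dialkoxy-3-silyloxybutadienes with acetylenic esters and ketones, which gives 2-alkoxy-4-hydroxyaryl carbonyl compounds after loss of alcohol. Ring E is closed by an intermolecular cycloaddition in which both new C–C bonds form suprafacially in one event, not by cyclisation of a chain, and it then becomes aromatic by elimination. No stereocentre is formed, since the ketal carbon of 9 carries two identical methoxy groups and the other ring atoms are sp2 or CH2. The step needs one orientation (the reverse would place both oxygens meta to the ketone), which the matched donor–acceptor polarisation secures. It also needs chemoselectivity, which follows because the terminal ynone is the only electron-poor, unhindered π-bond of 7, the ring B double bond being tetrasubstituted and aromatic. Because the ring is built on a two-carbon ynone, the crowded C3 never has to accept a preformed ortho-substituted aryl nucleophile.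

Step 6
Reactants: 10 [4,6-dimethoxy-2-(4-methoxyphenyl)-1-benzofuran-3-yl](4-hydroxy-2-methoxyphenyl)methanone
Product: 11 (2,4-dimethoxyphenyl)[4,6-dimethoxy-2-(4-methoxyphenyl)-1-benzofuran-3-yl]methanone
Conditions: MeI, K2CO3, acetone, reflux
Reagents that add atoms: iodomethane, CI
Why: Williamson O-methylation of the only free phenol removes the acidic OH before the Lewis-acid acylation and the enolate alkylation, and gives all oxygens the same robust protection.

Step 7
Reactants: 11 (2,4-dimethoxyphenyl)[4,6-dimethoxy-2-(4-methoxyphenyl)-1-benzofuran-3-yl]methanone; 12 4-methoxyphenylacetyl chloride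
Product: 13 1-[3-(2,4-dimethoxybenzoyl)-4,6-dimethoxy-2-(4-methoxyphenyl)-1-benzofuran-7-yl]-2-(4-methoxyphenyl)ethan-1-one
Conditions: 12 (1.1 equiv), SnCl4 (1.5 equiv), CH2Cl2, −20 → 0 °C; 1 M HCl
Reagents that add atoms: none
Why: Friedel–Crafts acylation: ring A is a phloroglucinol-type triether and the most nucleophilic arene of 11, while ring E is deactivated by its ketone and ring C is only anisole-like. Both open positions of ring A are activated by three oxygens, but C7 has one methoxy neighbour (the ring oxygen on its other side bears no substituent) and C5 lies between two, so substitution at C7 is expected, as is usual for 4,6-dimethoxybenzofurans.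

Step 8
Reactants: 13 1-[3-(2,4-dimethoxybenzoyl)-4,6-dimethoxy-2-(4-methoxyphenyl)-1-benzofuran-7-yl]-2-(4-methoxyphenyl)ethan-1-one; 14 chloromethyl phenyl sulfide
Product: 15 1-[3-(2,4-dimethoxybenzoyl)-4,6-dimethoxy-2-(4-methoxyphenyl)-1-benzofuran-7-yl]-2-(4-methoxyphenyl)-3-(phenylsulfanyl)propan-1-one (racemic)
Conditions: KOtBu (1.1 equiv), THF, 0 °C; then 14 (1.3 equiv), NaI (0.1 equiv), 0 °C → rt
Reagents that add atoms: none
Why: C-Alkylation of the potassium enolate of the deoxybenzoin (the only enolisable position, the C3 ketone having no α-hydrogen) with the soft α-halo sulfide, activated in the flask as the iodide by Finkelstein exchange; this α-phenylsulfanylmethylation stores the future methylene in a form that should be inert to BBr3. The new stereocentre forms as a racemate and is destroyed in step 10.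

Step 9
Reactants: 15 1-[3-(2,4-dimethoxybenzoyl)-4,6-dimethoxy-2-(4-methoxyphenyl)-1-benzofuran-7-yl]-2-(4-methoxyphenyl)-3-(phenylsulfanyl)propan-1-one
Product: 16 1-[3-(2,4-dihydroxybenzoyl)-4,6-dihydroxy-2-(4-hydroxyphenyl)-1-benzofuran-7-yl]-2-(4-hydroxyphenyl)-3-(phenylsulfanyl)propan-1-one (racemic)
Conditions: BBr3 (15 equiv), CH2Cl2, −78 °C → rt; then H2O, 0 °C
Reagents that add atoms: none
Why: Lewis-acid cleavage of all six aryl methyl ethers (O-complexation, then SN2 attack of bromide on methyl). The ketones, the benzofuran and the alkyl aryl sulfide should be inert, and no Michael acceptor is present at this stage.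

Step 10
Reactants: 16 1-[3-(2,4-dihydroxybenzoyl)-4,6-dihydroxy-2-(4-hydroxyphenyl)-1-benzofuran-7-yl]-2-(4-hydroxyphenyl)-3-(phenylsulfanyl)propan-1-one
Product: 18 1-[3-(2,4-dihydroxybenzoyl)-4,6-dihydroxy-2-(4-hydroxyphenyl)-1-benzofuran-7-yl]-2-(4-hydroxyphenyl)prop-2-en-1-one, via sulfoxide 17 (not isolated)
Conditions: mCPBA (1.0 equiv), THF, −78 °C; then dilute, 65 °C
Reagents that add atoms: none
Why: One equivalent of peracid at low temperature should oxidise sulfur much faster than the acyl-deactivated phenols, and sulfoxide 17 then undergoes thermal syn-elimination (Ei) of benzenesulfenic acid through the doubly activated benzylic α-hydrogen. The methylene is thus released without base, halide or Lewis acid, the conditions under which the C6 hydroxyl would add to it; the carbon and sulfur stereocentres disappear.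

## Compound list

1 | 3,5-dimethoxyphenol | COc1cc(O)cc(OC)c1 | starting material
2 | ethyl 3-(4-methoxyphenyl)propiolate | CCOC(=O)C#Cc1ccc(OC)cc1 | starting material
3 | ethyl 3-(3,5-dimethoxyphenoxy)-3-(4-methoxyphenyl)prop-2-enoate (E/Z mixture, geometry left open) | CCOC(=O)C=C(Oc1cc(OC)cc(OC)c1)c1ccc(OC)cc1 | intermediate
4 | ethyl 4,6-dimethoxy-2-(4-methoxyphenyl)-1-benzofuran-3-carboxylate | CCOC(=O)c1c(-c2ccc(OC)cc2)oc2cc(OC)cc(OC)c12 | intermediate
5 | N,4,6-trimethoxy-2-(4-methoxyphenyl)-N-methyl-1-benzofuran-3-carboxamide | CON(C)C(=O)c1c(-c2ccc(OC)cc2)oc2cc(OC)cc(OC)c12 | intermediate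
6 | ethynylmagnesium bromide | C#C[Mg]Br | starting material
7 | 1-[4,6-dimethoxy-2-(4-methoxyphenyl)-1-benzofuran-3-yl]prop-2-yn-1-one | C#CC(=O)c1c(-c2ccc(OC)cc2)oc2cc(OC)cc(OC)c12 | intermediate
8 | 1,1-dimethoxy-3-(trimethylsilyloxy)buta-1,3-diene | COC(OC)=CC(=C)O[Si](C)(C)C | starting material
9 | [4,6-dimethoxy-2-(4-methoxyphenyl)-1-benzofuran-3-yl][6,6-dimethoxy-4-(trimethylsilyloxy)cyclohexa-1,4-dien-1-yl]methanone | COc1ccc(cc1)-c1oc2cc(OC)cc(OC)c2c1C(=O)C1=CCC(O[Si](C)(C)C)=CC1(OC)OC | intermediate (not isolated)
10 | [4,6-dimethoxy-2-(4-methoxyphenyl)-1-benzofuran-3-yl](4-hydroxy-2-methoxyphenyl)methanone | COc1ccc(cc1)-c1oc2cc(OC)cc(OC)c2c1C(=O)c1ccc(O)cc1OC | intermediate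
11 | (2,4-dimethoxyphenyl)[4,6-dimethoxy-2-(4-methoxyphenyl)-1-benzofuran-3-yl]methanone | COc1ccc(cc1)-c1oc2cc(OC)cc(OC)c2c1C(=O)c1ccc(OC)cc1OC | intermediate
12 | 4-methoxyphenylacetyl chloride | COc1ccc(CC(=O)Cl)cc1 | starting material
13 | 1-[3-(2,4-dimethoxybenzoyl)-4,6-dimethoxy-2-(4-methoxyphenyl)-1-benzofuran-7-yl]-2-(4-methoxyphenyl)ethan-1-one | COc1ccc(CC(=O)c2c(OC)cc(OC)c3c(C(=O)c4ccc(OC)cc4OC)c(-c4ccc(OC)cc4)oc23)cc1 | intermediate
14 | chloromethyl phenyl sulfide | ClCSc1ccccc1 | starting material
15 | 1-[3-(2,4-dimethoxybenzoyl)-4,6-dimethoxy-2-(4-methoxyphenyl)-1-benzofuran-7-yl]-2-(4-methoxyphenyl)-3-(phenylsulfanyl)propan-1-one (racemic) | COc1ccc(cc1)C(CSc1ccccc1)C(=O)c1c(OC)cc(OC)c2c(C(=O)c3ccc(OC)cc3OC)c(-c3ccc(OC)cc3)oc12 | intermediate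
16 | 1-[3-(2,4-dihydroxybenzoyl)-4,6-dihydroxy-2-(4-hydroxyphenyl)-1-benzofuran-7-yl]-2-(4-hydroxyphenyl)-3-(phenylsulfanyl)propan-1-one (racemic) | Oc1ccc(cc1)C(CSc1ccccc1)C(=O)c1c(O)cc(O)c2c(C(=O)c3ccc(O)cc3O)c(-c3ccc(O)cc3)oc12 | intermediate
17 | 1-[3-(2,4-dihydroxybenzoyl)-4,6-dihydroxy-2-(4-hydroxyphenyl)-1-benzofuran-7-yl]-2-(4-hydroxyphenyl)-3-(phenylsulfinyl)propan-1-one (mixture of diastereomers) | Oc1ccc(cc1)C(CS(=O)c1ccccc1)C(=O)c1c(O)cc(O)c2c(C(=O)c3ccc(O)cc3O)c(-c3ccc(O)cc3)oc12 | intermediate (not isolated)
18 | 1-[3-(2,4-dihydroxybenzoyl)-4,6-dihydroxy-2-(4-hydroxyphenyl)-1-benzofuran-7-yl]-2-(4-hydroxyphenyl)prop-2-en-1-one | C=C(C(=O)c1c(O)cc(O)c2c(C(=O)c3ccc(O)cc3O)c(-c3ccc(O)cc3)oc12)c1ccc(O)cc1 | target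

## Step count and least certain steps

Total: 10 steps. Longest linear sequence: 10 steps (1 or 2 to 18); compounds 6, 8, 12 and 14 are purchased.

Step 5 (key step). The ynone is a vinylogous ester and a weaker dienophile than a simple aryl ynone. The cycloaddition may therefore be slow enough for the diene to be lost by hydrolysis, or the reaction may stop at a Mukaiyama–Michael adduct that closes differently or not at all. Fallback, from 5: 1-bromo-2,4-dimethoxybenzene is lithiated (nBuLi, THF, −78 °C) to (2,4-dimethoxyphenyl)lithium F1, which is added to Weinreb amide 5. The route is rejoined at 11, with ring E brought in preformed and 7, 10 and step 6 bypassed.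

Step 2. The trifluoroacetic acid formed at 110 °C may divert the very electron-rich aryloxyacrylate into acylative closure to a chromone, and catalyst turnover may be poor. Fallback, from 1: ortho-iodination (NIS, CH2Cl2, 0 °C; any 4-iodo isomer is separated) gives 2-iodo-3,5-dimethoxyphenol F2. Addition to 2 as in step 1 gives ethyl 3-(2-iodo-3,5-dimethoxyphenoxy)-3-(4-methoxyphenyl)prop-2-enoate F3. Intramolecular Heck-type closure with zerovalent palladium (Pd(OAc)2, PPh3, K2CO3, DMF, 90 °C) returns to the route at 4.

Step 4. Addition to the hindered, electron-rich amide may be incomplete, and the released amine may add to the ynone during the quench. Fallback, from 4: reduction (LiAlH4, THF, 0 °C) gives [4,6-dimethoxy-2-(4-methoxyphenyl)-1-benzofuran-3-yl]methanol F4. Oxidation (MnO2, CH2Cl2) gives 4,6-dimethoxy-2-(4-methoxyphenyl)-1-benzofuran-3-carbaldehyde F5. Addition of 6 (THF, −78 → 0 °C) gives 1-[4,6-dimethoxy-2-(4-methoxyphenyl)-1-benzofuran-3-yl]prop-2-yn-1-ol F6, and oxidation (MnO2 or Dess–Martin periodinane) returns to the route at 7.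

Step 7. Regiochemical leakage to C5 of ring A or to ring E, and Lewis-acid demethylation next to the new ketone, are the likely failures, because the activation of C5 and C7 differs only sterically. Fallback, from 11: Vilsmeier–Haack formylation (POCl3, DMF), a small electrophile with a strong C7 preference, gives 3-(2,4-dimethoxybenzoyl)-4,6-dimethoxy-2-(4-methoxyphenyl)-1-benzofuran-7-carbaldehyde F7. Addition of 4-methoxybenzylmagnesium chloride at −78 °C (aldehyde before the hindered diaryl ketone) gives (2,4-dimethoxyphenyl){7-[1-hydroxy-2-(4-methoxyphenyl)ethyl]-4,6-dimethoxy-2-(4-methoxyphenyl)-1-benzofuran-3-yl}methanone F8. Dess–Martin oxidation returns to the route at 13.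

Step 10. Over-oxidation at sulfur or oxidation of a phenol, and closure of the C6 hydroxyl onto the new enone while warm, are the likely failures; loss of the sulfide in step 9 would have the same consequence. Fallback, from 13, bypassing steps 8 to 10:
- BBr3 gives 1-[3-(2,4-dihydroxybenzoyl)-4,6-dihydroxy-2-(4-hydroxyphenyl)-1-benzofuran-7-yl]-2-(4-hydroxyphenyl)ethan-1-one F9.
- Silylation (TBSCl, imidazole, DMF, 50 °C) gives its hexakis(tert-butyldimethylsilyl) ether F10.
- α-Methylenation under non-basic conditions (paraformaldehyde, iPr2NH·CF3CO2H, THF, reflux) gives the hexakis(tert-butyldimethylsilyl) ether of 18, F11.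
- Buffered fluoride (Et3N·3HF, THF, 0 °C) returns to the route at 18.

## Further compounds

F1 | step 5 | (2,4-dimethoxyphenyl)lithium | [Li]c1ccc(OC)cc1OC
F2 | step 2 | 2-iodo-3,5-dimethoxyphenol | COc1cc(O)c(I)c(OC)c1
F3 | step 2 | ethyl 3-(2-iodo-3,5-dimethoxyphenoxy)-3-(4-methoxyphenyl)prop-2-enoate (E/Z mixture) | CCOC(=O)C=C(Oc1cc(OC)cc(OC)c1I)c1ccc(OC)cc1
F4 | step 4 | [4,6-dimethoxy-2-(4-methoxyphenyl)-1-benzofuran-3-yl]methanol | OCc1c(-c2ccc(OC)cc2)oc2cc(OC)cc(OC)c12
F5 | step 4 | 4,6-dimethoxy-2-(4-methoxyphenyl)-1-benzofuran-3-carbaldehyde | O=Cc1c(-c2ccc(OC)cc2)oc2cc(OC)cc(OC)c12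
F6 | step 4 | 1-[4,6-dimethoxy-2-(4-methoxyphenyl)-1-benzofuran-3-yl]prop-2-yn-1-ol (racemic) | C#CC(O)c1c(-c2ccc(OC)cc2)oc2cc(OC)cc(OC)c12
F7 | step 7 | 3-(2,4-dimethoxybenzoyl)-4,6-dimethoxy-2-(4-methoxyphenyl)-1-benzofuran-7-carbaldehyde | COc1ccc(cc1)-c1oc2c(C=O)c(OC)cc(OC)c2c1C(=O)c1ccc(OC)cc1OC
F8 | step 7 | (2,4-dimethoxyphenyl){7-[1-hydroxy-2-(4-methoxyphenyl)ethyl]-4,6-dimethoxy-2-(4-methoxyphenyl)-1-benzofuran-3-yl}methanone (racemic) | COc1ccc(CC(O)c2c(OC)cc(OC)c3c(C(=O)c4ccc(OC)cc4OC)c(-c4ccc(OC)cc4)oc23)cc1
F9 | step 10 | 1-[3-(2,4-dihydroxybenzoyl)-4,6-dihydroxy-2-(4-hydroxyphenyl)-1-benzofuran-7-yl]-2-(4-hydroxyphenyl)ethan-1-one | Oc1ccc(CC(=O)c2c(O)cc(O)c3c(C(=O)c4ccc(O)cc4O)c(-c4ccc(O)cc4)oc23)cc1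
F10 | step 10 | hexakis(tert-butyldimethylsilyl) ether of F9 | CC(C)(C)[Si](C)(C)Oc1ccc(CC(=O)c2c(O[Si](C)(C)C(C)(C)C)cc(O[Si](C)(C)C(C)(C)C)c3c(C(=O)c4ccc(O[Si](C)(C)C(C)(C)C)cc4O[Si](C)(C)C(C)(C)C)c(-c4ccc(O[Si](C)(C)C(C)(C)C)cc4)oc23)cc1
F11 | step 10 | hexakis(tert-butyldimethylsilyl) ether of 18 | C=C(C(=O)c1c(O[Si](C)(C)C(C)(C)C)cc(O[Si](C)(C)C(C)(C)C)c2c(C(=O)c3ccc(O[Si](C)(C)C(C)(C)C)cc3O[Si](C)(C)C(C)(C)C)c(-c3ccc(O[Si](C)(C)C(C)(C)C)cc3)oc12)c1ccc(O[Si](C)(C)C(C)(C)C)cc1
A1 | alternative 1 | ethyl 2-(3,5-dimethoxyphenyl)-3-(4-methoxyphenyl)-3-oxopropanoate | CCOC(=O)C(c1cc(OC)cc(OC)c1)C(=O)c1ccc(OC)cc1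
A2 | alternative 1 | ethyl 4,6-dimethoxy-2-(4-methoxyphenyl)-1-benzofuran-3-carboxylate | CCOC(=O)c1c(-c2ccc(OC)cc2)oc2cc(OC)cc(OC)c12
A3 | alternative 1 | ethyl 5,7-dimethoxy-2-(4-methoxyphenyl)-1-benzofuran-3-carboxylate | CCOC(=O)c1c(-c2ccc(OC)cc2)oc2c(OC)cc(OC)cc12
A4 | alternative 1 | ethyl 2-(2,4-dimethoxyphenyl)-3-(4-methoxyphenyl)-3-oxopropanoate | CCOC(=O)C(c1ccc(OC)cc1OC)C(=O)c1ccc(OC)cc1
A5 | alternative 2 | 7-methoxy-2-(4-methoxyphenyl)-3-(2,4,6-trihydroxyphenyl)-4H-chromen-4-one | COc1ccc(cc1)-c1oc2cc(OC)ccc2c(=O)c1-c1c(O)cc(O)cc1O
A6 | alternative 2 | [4,6-dihydroxy-2-(4-methoxyphenyl)-1-benzofuran-3-yl](2-hydroxy-4-methoxyphenyl)methanone | COc1ccc(cc1)-c1oc2cc(O)cc(O)c2c1C(=O)c1ccc(OC)cc1O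
A7 | alternative 3 | 3,5-dimethoxy-2-[(4-methoxyphenyl)ethynyl]phenol | COc1ccc(cc1)C#Cc1c(O)cc(OC)cc1OC
A8 | alternative 3 | 1-iodo-2,4-dimethoxybenzene | COc1ccc(I)c(OC)c1
A9 | alternative 3 | (2,4-dimethoxyphenyl)[4,6-dimethoxy-2-(4-methoxyphenyl)-1-benzofuran-3-yl]methanone | COc1ccc(cc1)-c1oc2cc(OC)cc(OC)c2c1C(=O)c1ccc(OC)cc1OC
A10 | alternative 3 | carbon monoxide | [C-]#[O+]
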